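**Retrosynthetic overview**
1. Target 7 ⇒ atromentin 4: the single enol acetate is put on last, by one O-acetylation of the quinone dianion.
2. Atromentin 4 ⇒ two molecules of an activated 4-hydroxyphenylpyruvate (S-phenyl thioester 2). Both ring C–C bonds (benzylic carbon to acyl carbon, head-to-tail) come from a Claisen then a Dieckmann condensation; the tetraketone formed is the keto tautomer of the dihydroxyquinone, so no redox step is needed.
3. Thioester 2 ⇒ 4-hydroxyphenylpyruvic acid 1 and thiophenol.
4. Ring order: only the central six-membered ring is built (step 2); both aryl rings come intact from 1 and the phenols are never protected.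

Assumption: the target has no stereocentre or stereoaxis, so it is one achiral compound and no enantioselective step is needed; the four oxygens of the central ring are equivalent by symmetry and tautomerism, so only one monoacetate on that ring exists.

**Step 1**
Reactants: 1 4-hydroxyphenylpyruvic acid (3-(4-hydroxyphenyl)-2-oxopropanoic acid, crystalline Z-enol)
Product: 2 S-phenyl 3-(4-hydroxyphenyl)-2-oxopropanethioate (present mainly as its Z-enol)
Conditions: PhSH (1.3 equiv), DCC (1.05 equiv), DMAP (5 mol %), CH2Cl2/THF, −10 → 0 °C, 2 h; filter, short silica column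
Reagents that add atoms: thiophenol, Sc1ccccc1
Why: Steglich-type carbodiimide thioesterification, in which the thiol is by far the best nucleophile present and so outruns acylation of the phenol and of the hydrogen-bonded enol OH, giving an isolable thioester that mimics the enzyme-bound acyl unit; no stereocentre is formed.

**Step 2**
Reactants: 2 S-phenyl 3-(4-hydroxyphenyl)-2-oxopropanethioate (two molecules)
Product: 4 atromentin (2,5-dihydroxy-3,6-bis(4-hydroxyphenyl)-1,4-benzoquinone), via linear Claisen adduct 3 (not isolated)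
Conditions: MgBr2·OEt2 (1.5 equiv), iPr2NEt (3.5 equiv), CH2Cl2/THF (0.5 M), 0 → 40 °C, Ar, 12 h; then 1 M HCl, air; filter the bronze solid, wash with CH2Cl2
Reagents that add atoms: none
Why: Proposed new method: soft enolisation with MgBr2·OEt2 and iPr2NEt turns all of enol 2 into a chelated magnesium enolate, so no keto tautomer is left as an aldol acceptor and the S-phenyl thioester (cross-conjugated to the enolate, hence not deactivated, and activated by magnesium) is the only electrophile; intermolecular C-acylation at the benzylic carbon (Claisen) gives 3, whose 2-aryl-1,3-dicarbonyl chelate makes that step irreversible, and enolisation of the remaining ArCH2CO unit closes the six-membered ring onto the second thioester (6-exo-trig Dieckmann) to a cyclohexane-1,2,4,5-tetraone that is simply the keto tautomer of 4, so no oxidation is needed and the doubly vinylogous carboxylate dianion is the thermodynamic sink into which O-acylated side products (aryl or enol esters, still active esters) can also drain; the closest known reaction types are the magnesium-mediated soft-enolisation crossed Claisen condensation of thioesters and the Dieckmann condensation; no stereocentre is formed.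

**Step 3**
Reactants: 4 atromentin
Product: 7 4-hydroxy-2,5-bis(4-hydroxyphenyl)-3,6-dioxocyclohexa-1,4-dien-1-yl acetate (target), via atromentin disodium salt 5 (not isolated), via monoacetate sodium salt 6 (not isolated)
Conditions: NaH (2.0 equiv), DMF, 0 °C, 20 min; Ac2O (1.0 equiv), −40 °C, 30 min; 1 M HCl (2.0 equiv), −20 → 0 °C, ice-water, filter
Reagents that add atoms: acetic anhydride, CC(=O)OC(C)=O
Why: O-acylation of a carboxylate-type anion (mixed vinylogous anhydride formation), selective because two equivalents of base ionise only the two vinylogous-acid OH groups (pKa about 3 and 6) and leave the phenols (pKa about 10) neutral, the dianion is much more nucleophilic than the mono-acetylated monoanion, any diacetate would be cleaved again by the acetate released, and the equivalence of the four ring oxygens allows only one monoacetate; no stereocentre is formed.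

**Compound list**
1 | 4-hydroxyphenylpyruvic acid (3-(4-hydroxyphenyl)-2-oxopropanoic acid; drawn as keto tautomer) | O=C(O)C(=O)Cc1ccc(O)cc1 | starting material
2 | S-phenyl 3-(4-hydroxyphenyl)-2-oxopropanethioate (drawn as keto tautomer; Z-enol predominant) | O=C(Cc1ccc(O)cc1)C(=O)Sc1ccccc1 | intermediate
3 | S-phenyl 3,6-bis(4-hydroxyphenyl)-2,4,5-trioxohexanethioate (linear Claisen adduct, not isolated; C3 enolised, no defined configuration) | O=C(Sc1ccccc1)C(=O)C(c1ccc(O)cc1)C(=O)C(=O)Cc1ccc(O)cc1 | intermediate
4 | atromentin (2,5-dihydroxy-3,6-bis(4-hydroxyphenyl)cyclohexa-2,5-diene-1,4-dione) | O=C1C(O)=C(c2ccc(O)cc2)C(=O)C(O)=C1c1ccc(O)cc1 | intermediate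
5 | disodium 2,5-bis(4-hydroxyphenyl)-3,6-dioxocyclohexa-1,4-diene-1,4-bis(olate) (atromentin disodium salt, not isolated) | [Na+].[Na+].[O-]C1=C(c2ccc(O)cc2)C(=O)C([O-])=C(c2ccc(O)cc2)C1=O | intermediate
6 | sodium 4-(acetyloxy)-2,5-bis(4-hydroxyphenyl)-3,6-dioxocyclohexa-1,4-dien-1-olate (monoacetate sodium salt, not isolated) | [Na+].CC(=O)OC1=C(c2ccc(O)cc2)C(=O)C([O-])=C(c2ccc(O)cc2)C1=O | intermediate
7 | 4-hydroxy-2,5-bis(4-hydroxyphenyl)-3,6-dioxocyclohexa-1,4-dien-1-yl acetate (2-O-acetylatromentin, achiral) | CC(=O)OC1=C(c2ccc(O)cc2)C(=O)C(O)=C(c2ccc(O)cc2)C1=O | target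

**Totals**
Total step count: 3. Longest linear sequence: 3 steps (1 → 2 → 4 → 7).

**Steps most likely to fail, with fallbacks**

Step 2 carries the highest risk. Arylpyruvates normally follow the aldol and lactonisation manifold, the free phenols can be acylated, and the cascade may stall at 3. The fallback sets out from 2 and comes back at 4. Both hydroxyl groups of 2 are silylated (Et3SiCl, imidazole, CH2Cl2, 0 °C) to give S-phenyl (Z)-2-(triethylsilyloxy)-3-[4-(triethylsilyloxy)phenyl]prop-2-enethioate F1, a latent enolate with neither a ketone nor an acidic proton. An anhydrous fluoride source (tetrabutylammonium difluorotriphenylsilicate, 2.2 equiv, THF, −78 → 20 °C) then releases the ammonium enolate in a medium without any proton donor. The keto tautomer needed for aldol addition therefore cannot form, and C-acylation by the thioester (Claisen, then Dieckmann) is the only carbon–carbon bond-forming path. The aryl silyl ethers are cleaved in the same operation, and acidic work-up in air delivers 4.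

Step 3 can fail by over-acetylation, by acetylation of a phenol, or by hydrolysis of the vinylogous anhydride during work-up. The fallback sets out from 4 and comes back at 7 with the phenols masked. Silylation of 4 (TBSCl 2.5 equiv, imidazole, DMF, 20 °C, then methanol, which cleaves any silyl ester on the acidic quinone oxygens) gives 2,5-dihydroxy-3,6-bis[4-(tert-butyldimethylsilyloxy)phenyl]-1,4-benzoquinone F2. NaH (2.0 equiv, THF, 0 °C) converts it into disodium 2,5-bis[4-(tert-butyldimethylsilyloxy)phenyl]-3,6-dioxocyclohexa-1,4-diene-1,4-bis(olate) F3. Ac2O (1.0 equiv, −40 °C) gives sodium 4-(acetyloxy)-2,5-bis[4-(tert-butyldimethylsilyloxy)phenyl]-3,6-dioxocyclohexa-1,4-dien-1-olate F4, and cold dilute HCl gives 4-hydroxy-2,5-bis[4-(tert-butyldimethylsilyloxy)phenyl]-3,6-dioxocyclohexa-1,4-dien-1-yl acetate F5. This compound can only be under- or over-acetylated on the quinone and is purified on silica. Aqueous HF in MeCN at 0 °C (acidic, non-nucleophilic) removes the two aryl silyl ethers without touching the enol acetate and gives 7.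

Step 1 can fail because a carbodiimide coupling on an unprotected enol acid that also bears a phenol may give N-acylurea, phenol esters or oligomers. The fallback sets out from 1 and comes back at 2. Persilylation of 1 (TBSCl 3.5 equiv, imidazole, DMF, 20 °C) gives tert-butyldimethylsilyl (Z)-2-(tert-butyldimethylsilyloxy)-3-[4-(tert-butyldimethylsilyloxy)phenyl]prop-2-enoate F6. The silyl ester is converted directly into the acid chloride with (COCl)2 and catalytic DMF (CH2Cl2, 0 °C), giving (Z)-2-(tert-butyldimethylsilyloxy)-3-[4-(tert-butyldimethylsilyloxy)phenyl]prop-2-enoyl chloride F7. Trapping with PhSH and pyridine (CH2Cl2, 0 °C) gives S-phenyl (Z)-2-(tert-butyldimethylsilyloxy)-3-[4-(tert-butyldimethylsilyloxy)phenyl]prop-2-enethioate F8. Aqueous HF in MeCN (0 °C), to which the thioester is stable, cleaves both silyl ethers and gives 2.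

**Further compounds**
F1 | step 2 | S-phenyl (Z)-2-(triethylsilyloxy)-3-[4-(triethylsilyloxy)phenyl]prop-2-enethioate | O=C(Sc1ccccc1)/C(O[Si](CC)(CC)CC)=C/c1ccc(O[Si](CC)(CC)CC)cc1
F2 | step 3 | 2,5-dihydroxy-3,6-bis[4-(tert-butyldimethylsilyloxy)phenyl]-1,4-benzoquinone | O=C1C(O)=C(c2ccc(O[Si](C)(C)C(C)(C)C)cc2)C(=O)C(O)=C1c1ccc(O[Si](C)(C)C(C)(C)C)cc1
F3 | step 3 | disodium 2,5-bis[4-(tert-butyldimethylsilyloxy)phenyl]-3,6-dioxocyclohexa-1,4-diene-1,4-bis(olate) | [Na+].[Na+].[O-]C1=C(c2ccc(O[Si](C)(C)C(C)(C)C)cc2)C(=O)C([O-])=C(c2ccc(O[Si](C)(C)C(C)(C)C)cc2)C1=O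
F4 | step 3 | sodium 4-(acetyloxy)-2,5-bis[4-(tert-butyldimethylsilyloxy)phenyl]-3,6-dioxocyclohexa-1,4-dien-1-olate | [Na+].CC(=O)OC1=C(c2ccc(O[Si](C)(C)C(C)(C)C)cc2)C(=O)C([O-])=C(c2ccc(O[Si](C)(C)C(C)(C)C)cc2)C1=O
F5 | step 3 | 4-hydroxy-2,5-bis[4-(tert-butyldimethylsilyloxy)phenyl]-3,6-dioxocyclohexa-1,4-dien-1-yl acetate | CC(=O)OC1=C(c2ccc(O[Si](C)(C)C(C)(C)C)cc2)C(=O)C(O)=C(c2ccc(O[Si](C)(C)C(C)(C)C)cc2)C1=O
F6 | step 1 | tert-butyldimethylsilyl (Z)-2-(tert-butyldimethylsilyloxy)-3-[4-(tert-butyldimethylsilyloxy)phenyl]prop-2-enoate | CC(C)(C)[Si](C)(C)OC(=O)/C(O[Si](C)(C)C(C)(C)C)=C/c1ccc(O[Si](C)(C)C(C)(C)C)cc1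
F7 | step 1 | (Z)-2-(tert-butyldimethylsilyloxy)-3-[4-(tert-butyldimethylsilyloxy)phenyl]prop-2-enoyl chloride | O=C(Cl)/C(O[Si](C)(C)C(C)(C)C)=C/c1ccc(O[Si](C)(C)C(C)(C)C)cc1
F8 | step 1 | S-phenyl (Z)-2-(tert-butyldimethylsilyloxy)-3-[4-(tert-butyldimethylsilyloxy)phenyl]prop-2-enethioate | O=C(Sc1ccccc1)/C(O[Si](C)(C)C(C)(C)C)=C/c1ccc(O[Si](C)(C)C(C)(C)C)cc1
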